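**Plan**

- Retrosynthesis: after removing the two ring-B methyl ethers and the silicon protecting groups, ring B is opened at C1'–C2' and C1'–C6'; then the O8–C4' bond is cut, then the C1–C7 bond between ring A and the side chain.
- Forward: ring A is joined to a lactate-derived chain, the ketone is reduced, a pentane-2,4-dione is attached to O8 through its central carbon, and ring B (the only ring formed) is built last around that oxygen.
- Enabling feature: C3', C4' and C5' of ring B carry three adjacent oxygens and C1', para to C4', carries the propenyl group. This is the oxygen pattern of a 3-alkoxy-2,4,6-trione: C2'–C6' with O3', O5' and the ether oxygen come from the alkoxy-diketone, C1' and the propenyl group from crotonic acid.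
- Stereochemistry: C8 (S) is the stereocentre of ethyl (S)-lactate and its C–O bond is never broken; C7 (R) is set by chelation-controlled hydride reduction of the α-benzyloxy ketone; the E olefin comes from (E)-but-2-enoyl chloride.

Key step: step 11

Remark: ring A is C1–C6, the side chain is C7 (carbinol), C8 (ether carbon) and C9 (methyl), ring B is C1'–C6'. SEM = 2-(trimethylsilyl)ethoxymethyl, TBS = tert-butyldimethylsilyl. LiN(i-Pr)2 and Zn(BH4)2 are assumed to be taken from pre-made stock solutions.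

**Route**

Step 1
Reactants: 1 4-bromo-2,6-dimethoxyphenol
Product: 2 [2-({4-bromo-2,6-dimethoxyphenoxy}methoxy)ethyl]trimethylsilane
Conditions: NaH, THF, 0 °C; SEMCl, 0 °C → rt
Reagents that add atoms: 2-(trimethylsilyl)ethoxymethyl chloride, C[Si](C)(C)CCOCCl
Why: Williamson-type O-alkylation of the sodium phenoxide by the reactive chloromethyl ether should proceed despite the two flanking methoxy groups and gives an acetal that tolerates organolithium, hydride, hydrogenolysis and enolate conditions but is cleaved by fluoride.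

Step 2
Reactants: 3 ethyl (S)-lactate
Product: 4 ethyl (2S)-2-(benzyloxy)propanoate
Conditions: benzyl 2,2,2-trichloroacetimidate, TfOH (cat.), cyclohexane–CH2Cl2, rt
Reagents that add atoms: benzyl 2,2,2-trichloroacetimidate, ClC(Cl)(Cl)C(=N)OCc1ccccc1
Why: Acid-catalysed imidate benzylation etherifies the secondary alcohol without base, so the lactate stereocentre (the future C8) cannot enolise and racemise.

Step 3
Reactants: 4 ethyl (2S)-2-(benzyloxy)propanoate
Product: 5 (2S)-2-(benzyloxy)-N-methoxy-N-methylpropanamide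
Conditions: MeNH(OMe)·HCl, i-PrMgCl, THF, −20 → 0 °C
Reagents that add atoms: N,O-dimethylhydroxylamine hydrochloride, CNOC.Cl
Why: Aminolysis of the ester by the chloromagnesium amide made in the flask (Weinreb amide formation) is fast at low temperature and leaves the α-alkoxy stereocentre untouched.

Step 4
Reactants: 2 [2-({4-bromo-2,6-dimethoxyphenoxy}methoxy)ethyl]trimethylsilane; 5 (2S)-2-(benzyloxy)-N-methoxy-N-methylpropanamide
Product: 8 (2S)-2-(benzyloxy)-1-[3,5-dimethoxy-4-(SEM-oxy)phenyl]propan-1-one, via aryllithium 6 (not isolated), via tetrahedral lithium adduct 7 (not isolated)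
Conditions: 2, n-BuLi, THF, −78 °C; then 5, −78 → −40 °C; aq. NH4Cl
Reagents that add atoms: none
Why: Bromine–lithium exchange followed by the Weinreb ketone synthesis forms the C1–C7 bond, the chelated adduct stopping the reaction at the ketone stage and the low temperature preventing enolisation next to the benzyloxy group.

Step 5
Reactants: 8 (2S)-2-(benzyloxy)-1-[3,5-dimethoxy-4-(SEM-oxy)phenyl]propan-1-one
Product: 9 (1R,2S)-2-(benzyloxy)-1-[3,5-dimethoxy-4-(SEM-oxy)phenyl]propan-1-ol
Conditions: Zn(BH4)2, Et2O, −30 → 0 °C; aq. NH4Cl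
Reagents that add atoms: none
Why: Chelation-controlled ketone reduction (Cram chelate model), in which zinc ties the carbonyl and benzyloxy oxygens into a five-membered chelate and hydride enters from the face bearing the C8 hydrogen and not the methyl group, should set C7 as R and give the anti alcohol.

Step 6
Reactants: 9 (1R,2S)-2-(benzyloxy)-1-[3,5-dimethoxy-4-(SEM-oxy)phenyl]propan-1-ol
Product: 10 (1R,2S)-2-(benzyloxy)-1-(TBS-oxy)-1-[3,5-dimethoxy-4-(SEM-oxy)phenyl]propane
Conditions: TBSCl, imidazole, DMF, rt → 40 °C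
Reagents that add atoms: tert-butyldimethylsilyl chloride, CC(C)(C)[Si](C)(C)Cl
Why: Imidazole-mediated silylation of the secondary alcohol is neutral towards the SEM acetal and blocks O7 for the carbene and enolate steps that follow.

Step 7
Reactants: 10 (1R,2S)-2-(benzyloxy)-1-(TBS-oxy)-1-[3,5-dimethoxy-4-(SEM-oxy)phenyl]propane
Product: 11 (1R,2S)-1-(TBS-oxy)-1-[3,5-dimethoxy-4-(SEM-oxy)phenyl]propan-2-ol
Conditions: H2 (1 atm), Pd/C, EtOAc, rt
Reagents that add atoms: none
Why: Catalytic hydrogenolysis cleaves the unhindered benzyl ether and frees O8, while the secondary C7–O bond, shielded as a bulky silyl ether, and the SEM acetal should survive in a neutral aprotic solvent.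

Step 8
Reactants: 12 pentane-2,4-dione
Product: 13 3-diazopentane-2,4-dione
Conditions: 4-acetamidobenzenesulfonyl azide, Et3N, MeCN, 0 °C → rt
Reagents that add atoms: 4-acetamidobenzenesulfonyl azide, CC(=O)Nc1ccc(cc1)S(=O)(=O)N=[N+]=[N-]
Why: Regitz diazo transfer to the doubly activated methylene of a 1,3-diketone is a standard, high-yielding reaction.

Step 9
Reactants: 11 (1R,2S)-1-(TBS-oxy)-1-[3,5-dimethoxy-4-(SEM-oxy)phenyl]propan-2-ol; 13 3-diazopentane-2,4-dione
Product: 14 3-{[(1R,2S)-1-(TBS-oxy)-1-[3,5-dimethoxy-4-(SEM-oxy)phenyl]propan-2-yl]oxy}pentane-2,4-dione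
Conditions: Rh2(OAc)4 (2 mol %), slow addition of 13, ClCH2CH2Cl, 80 °C
Reagents that add atoms: none
Why: Rhodium-carbenoid O–H insertion (oxonium ylide, then proton shift) forms the O8–C4' bond under neutral conditions without touching the C8–O bond, so C8 keeps its configuration and the silyl ether cannot migrate.

Step 10
Reactants: 15 (E)-but-2-enoyl chloride
Product: 16 (E)-N-methoxy-N-methylbut-2-enamide
Conditions: MeNH(OMe)·HCl, pyridine, CH2Cl2, 0 °C → rt
Reagents that add atoms: N,O-dimethylhydroxylamine hydrochloride, CNOC.Cl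
Why: N-Acylation of N,O-dimethylhydroxylamine by the acid chloride (Weinreb amide formation) is routine and leaves the E double bond unchanged.

Step 11
Reactants: 14 3-{[(1R,2S)-1-(TBS-oxy)-1-[3,5-dimethoxy-4-(SEM-oxy)phenyl]propan-2-yl]oxy}pentane-2,4-dione; 16 (E)-N-methoxy-N-methylbut-2-enamide
Product: 21 2-{[(1R,2S)-1-(TBS-oxy)-1-[3,5-dimethoxy-4-(SEM-oxy)phenyl]propan-2-yl]oxy}-5-[(E)-prop-1-en-1-yl]benzene-1,3-diol, via dilithium dienediolate 17 (not isolated), via tetrahedral adduct 18 (not isolated), via triketone 19 (not isolated), via cyclic aldol 20 (not isolated)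
Conditions: LiN(i-Pr)2 (2.3 equiv), THF, −78 → 0 °C; 16 (1.3 equiv), −78 → −20 °C; then aq. LiOH (1 M)–MeOH, 0 °C → rt; aq. NH4Cl
Reagents that add atoms: none
Why: Two equivalents of LiN(i-Pr)2 turn the symmetrical dione 14 into dianion 17, whose terminal carbanion adds 1,2 to the carbonyl of amide 16 (Claisen-type acylation of a β-diketone dianion) to give the chelated adduct 18, which keeps the new acyl group masked until water is added, so neither a second acylation nor proton transfer from the more acidic triketone can consume the dianion. When 18 collapses in aqueous LiOH the triketone 19 is released, its methyl ketone carbon C6' adds as the enolate to the crotonyl carbonyl C1' in an intramolecular aldol reaction that closes ring B in the 6-(enolendo)-exo-trig mode to give 20, and E1cB loss of water followed by enolisation of the two remaining carbonyl groups should deliver the aromatic 2-alkoxyresorcinol 21. The closest known reaction type is the base-induced cyclisation of 2,4,6-triketones to 5-substituted resorcinols. No stereocentre is created, the carbinol carbon of 20 is lost on dehydration, and C7 and C8 carry no acidic hydrogen and pass through unchanged. The step needs 1,2- over 1,4-attack on the crotonyl donor, which the hard lithium carbanion and the chelating N-methoxy-N-methyl amide should secure, and carbon over oxygen ring closure, which is favoured because C6'→C1' is the only carbon closure to an unstrained ring, the oxa-Michael and hemiketal adducts are reversible in base and drain through the irreversible aromatisation, and the absence of acid suppresses dehydration to a 4-pyranone. The olefin stays conjugated throughout and keeps its more stable E geometry.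

Step 12
Reactants: 21 2-{[(1R,2S)-1-(TBS-oxy)-1-[3,5-dimethoxy-4-(SEM-oxy)phenyl]propan-2-yl]oxy}-5-[(E)-prop-1-en-1-yl]benzene-1,3-diol
Product: 22 (1R,2S)-1-(TBS-oxy)-1-[3,5-dimethoxy-4-(SEM-oxy)phenyl]-2-{2,6-dimethoxy-4-[(E)-prop-1-en-1-yl]phenoxy}propane
Conditions: MeI, K2CO3, acetone, 50 °C
Reagents that add atoms: iodomethane, CI
Why: Williamson O-methylation of the two phenoxides installs both ring-B methoxy groups, and the alkyl silyl ether, the SEM acetal and the olefin are inert to carbonate.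

Step 13
Reactants: 22 (1R,2S)-1-(TBS-oxy)-1-[3,5-dimethoxy-4-(SEM-oxy)phenyl]-2-{2,6-dimethoxy-4-[(E)-prop-1-en-1-yl]phenoxy}propane
Product: 23 (1R,2S)-2-{2,6-dimethoxy-4-[(E)-prop-1-en-1-yl]phenoxy}-1-(4-hydroxy-3,5-dimethoxyphenyl)propan-1-ol
Conditions: TBAF (excess), THF, rt → 50 °C; aq. NH4Cl
Reagents that add atoms: none
Why: Fluoride-induced desilylation cleaves the TBS ether directly and the SEM acetal by fragmentation to ethene and formaldehyde, under non-acidic conditions that cannot ionise the benzylic C7–O bond, so both stereocentres should persist.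

**Compound list**

1 | 4-bromo-2,6-dimethoxyphenol | COc1cc(Br)cc(OC)c1O | starting material
2 | [2-({4-bromo-2,6-dimethoxyphenoxy}methoxy)ethyl]trimethylsilane (SEM ether of 1) | COc1cc(Br)cc(OC)c1OCOCC[Si](C)(C)C | intermediate
3 | ethyl (S)-lactate | C[C@H](O)C(=O)OCC | starting material
4 | ethyl (2S)-2-(benzyloxy)propanoate | C[C@H](OCc1ccccc1)C(=O)OCC | intermediate
5 | (2S)-2-(benzyloxy)-N-methoxy-N-methylpropanamide | C[C@H](OCc1ccccc1)C(=O)N(C)OC | intermediate
6 | [3,5-dimethoxy-4-(SEM-oxy)phenyl]lithium | [Li]c1cc(OC)c(OCOCC[Si](C)(C)C)c(OC)c1 | intermediate (not isolated)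
7 | lithium (2S)-2-(benzyloxy)-1-[3,5-dimethoxy-4-(SEM-oxy)phenyl]-1-[methoxy(methyl)amino]propan-1-olate (C1 configuration undefined) | C[C@H](OCc1ccccc1)C([O-])(N(C)OC)c1cc(OC)c(OCOCC[Si](C)(C)C)c(OC)c1.[Li+] | intermediate (not isolated)
8 | (2S)-2-(benzyloxy)-1-[3,5-dimethoxy-4-(SEM-oxy)phenyl]propan-1-one | C[C@H](OCc1ccccc1)C(=O)c1cc(OC)c(OCOCC[Si](C)(C)C)c(OC)c1 | intermediate
9 | (1R,2S)-2-(benzyloxy)-1-[3,5-dimethoxy-4-(SEM-oxy)phenyl]propan-1-ol | c1ccccc1CO[C@@H](C)[C@H](O)c1cc(OC)c(OCOCC[Si](C)(C)C)c(OC)c1 | intermediate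
10 | (1R,2S)-2-(benzyloxy)-1-(TBS-oxy)-1-[3,5-dimethoxy-4-(SEM-oxy)phenyl]propane | c1ccccc1CO[C@@H](C)[C@H](O[Si](C)(C)C(C)(C)C)c1cc(OC)c(OCOCC[Si](C)(C)C)c(OC)c1 | intermediate
11 | (1R,2S)-1-(TBS-oxy)-1-[3,5-dimethoxy-4-(SEM-oxy)phenyl]propan-2-ol | O[C@@H](C)[C@H](O[Si](C)(C)C(C)(C)C)c1cc(OC)c(OCOCC[Si](C)(C)C)c(OC)c1 | intermediate
12 | pentane-2,4-dione | CC(=O)CC(C)=O | starting material
13 | 3-diazopentane-2,4-dione | CC(=O)C(=[N+]=[N-])C(C)=O | intermediate
14 | 3-{[(1R,2S)-1-(TBS-oxy)-1-[3,5-dimethoxy-4-(SEM-oxy)phenyl]propan-2-yl]oxy}pentane-2,4-dione | CC(=O)C(O[C@@H](C)[C@H](O[Si](C)(C)C(C)(C)C)c1cc(OC)c(OCOCC[Si](C)(C)C)c(OC)c1)C(C)=O | intermediate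
15 | (E)-but-2-enoyl chloride | C/C=C/C(Cl)=O | starting material
16 | (E)-N-methoxy-N-methylbut-2-enamide | C/C=C/C(=O)N(C)OC | intermediate
17 | dilithium penta-1,3-diene-2,4-diolate of 14 (dianion) | [Li+].[Li+].C=C([O-])C(O[C@@H](C)[C@H](O[Si](C)(C)C(C)(C)C)c1cc(OC)c(OCOCC[Si](C)(C)C)c(OC)c1)=C(C)[O-] | intermediate (not isolated)
18 | dilithium salt of the tetrahedral adduct of 17 and 16 (carbinol configuration undefined) | C/C=C/C([O-])(N(C)OC)CC(=O)C(O[C@@H](C)[C@H](O[Si](C)(C)C(C)(C)C)c1cc(OC)c(OCOCC[Si](C)(C)C)c(OC)c1)=C(C)[O-].[Li+].[Li+] | intermediate (not isolated)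
19 | (7E)-3-{[(1R,2S)-1-(TBS-oxy)-1-[3,5-dimethoxy-4-(SEM-oxy)phenyl]propan-2-yl]oxy}non-7-ene-2,4,6-trione | C/C=C/C(=O)CC(=O)C(O[C@@H](C)[C@H](O[Si](C)(C)C(C)(C)C)c1cc(OC)c(OCOCC[Si](C)(C)C)c(OC)c1)C(C)=O | intermediate (not isolated)
20 | 5-hydroxy-2-{[(1R,2S)-1-(TBS-oxy)-1-[3,5-dimethoxy-4-(SEM-oxy)phenyl]propan-2-yl]oxy}-5-[(E)-prop-1-en-1-yl]cyclohexane-1,3-dione (ring configuration undefined) | C/C=C/C1(O)CC(=O)C(O[C@@H](C)[C@H](O[Si](C)(C)C(C)(C)C)c2cc(OC)c(OCOCC[Si](C)(C)C)c(OC)c2)C(=O)C1 | intermediate (not isolated)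
21 | 2-{[(1R,2S)-1-(TBS-oxy)-1-[3,5-dimethoxy-4-(SEM-oxy)phenyl]propan-2-yl]oxy}-5-[(E)-prop-1-en-1-yl]benzene-1,3-diol | C/C=C/c1cc(O)c(O[C@@H](C)[C@H](O[Si](C)(C)C(C)(C)C)c2cc(OC)c(OCOCC[Si](C)(C)C)c(OC)c2)c(O)c1 | intermediate
22 | (1R,2S)-1-(TBS-oxy)-1-[3,5-dimethoxy-4-(SEM-oxy)phenyl]-2-{2,6-dimethoxy-4-[(E)-prop-1-en-1-yl]phenoxy}propane | C/C=C/c1cc(OC)c(O[C@@H](C)[C@H](O[Si](C)(C)C(C)(C)C)c2cc(OC)c(OCOCC[Si](C)(C)C)c(OC)c2)c(OC)c1 | intermediate
23 | (1R,2S)-2-{2,6-dimethoxy-4-[(E)-prop-1-en-1-yl]phenoxy}-1-(4-hydroxy-3,5-dimethoxyphenyl)propan-1-ol (7R,8S) | C/C=C/c1cc(OC)c(O[C@@H](C)[C@H](O)c2cc(OC)c(O)c(OC)c2)c(OC)c1 | target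

**Step count**

Total steps: 13. Longest linear sequence: 10 steps (steps 2, 3, 4, 5, 6, 7, 9, 11, 12, 13, from ethyl (S)-lactate).

**Steps most likely to fail**

1. Step 11. The crotonyl amide may suffer conjugate addition or γ-deprotonation during the acylation. In the hydroxide stage, ring closure through oxygen (oxa-Michael addition to the enone) or retro-Claisen loss of an acetyl group may outrun the carbon aldol. The fallback removes the enone from the ring-forming step and adds the propenyl group afterwards; it sets out from 14 and returns at 22. The dianion of 14 (LiN(i-Pr)2, 3.3 equiv, the extra equivalent taking up the acidic proton of the product) would be acylated with ethyl 2,2-diethoxyacetate to the diethoxymethyl triketone F1. This has no Michael acceptor and a more electrophilic ketone at the future C1', and the same aldol cyclodehydration in aqueous LiOH should give the 5-(diethoxymethyl)resorcinol F2. Methylation (MeI, K2CO3) would give the dimethyl ether acetal F3, mild hydrolysis (PPTS, acetone–H2O) the benzaldehyde F4, and Takai–Utimoto ethylidenation (CH3CHI2, CrCl2, THF) should form the E-propenyl group and arrive at 22.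

2. Step 9. Capture of the doubly acyl-substituted rhodium carbenoid by the hindered secondary alcohol may be slow, so that Wolff rearrangement, carbene dimerisation or insertion into traces of water take over. The fallback uses the more reactive mono-acyl carbenoid and builds the second acetyl group afterwards; it sets out from 11 and returns at 14. O–H insertion of ethyl diazoacetate (Rh2(OAc)4, CH2Cl2, rt) would give the alkoxyacetate F5, and MeNH(OMe)·HCl/i-PrMgCl the Weinreb amide F6. Its lithium enolate (LiN(i-Pr)2, THF, −78 °C), which can form at only one carbon, would add to acetaldehyde to give the hydroxy amide F7 as a mixture of diastereomers at centres that are erased later. MeMgBr would give the hydroxy ketone F8, and Dess–Martin oxidation of the secondary alcohol would give dione 14.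

3. Step 13. Fluoride attack on the aryl SEM acetal, flanked by two methoxy groups, may be incomplete at a temperature the liberated phenoxide tolerates; prolonged heating in basic fluoride could start quinone-methide formation with epimerisation at C7 or cleavage of the aryl ether. The fallback removes the two groups one at a time by non-basic reagents; it sets out from 22 and ends at 23. MgBr2·OEt2 in Et2O–MeNO2 should cleave the SEM acetal by chelation and leave the alkyl silyl ether, giving the silyl-protected phenol F9, and HF·pyridine in THF–pyridine at 0 °C would then remove the TBS group to give 23.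

**Further compounds**

F1 | step 11 | 1,1-diethoxy-5-{[(1R,2S)-1-(TBS-oxy)-1-[3,5-dimethoxy-4-(SEM-oxy)phenyl]propan-2-yl]oxy}heptane-2,4,6-trione | CCOC(OCC)C(=O)CC(=O)C(O[C@@H](C)[C@H](O[Si](C)(C)C(C)(C)C)c1cc(OC)c(OCOCC[Si](C)(C)C)c(OC)c1)C(C)=O
F2 | step 11 | 5-(diethoxymethyl)-2-{[(1R,2S)-1-(TBS-oxy)-1-[3,5-dimethoxy-4-(SEM-oxy)phenyl]propan-2-yl]oxy}benzene-1,3-diol | CCOC(OCC)c1cc(O)c(O[C@@H](C)[C@H](O[Si](C)(C)C(C)(C)C)c2cc(OC)c(OCOCC[Si](C)(C)C)c(OC)c2)c(O)c1
F3 | step 11 | (1R,2S)-2-[4-(diethoxymethyl)-2,6-dimethoxyphenoxy]-1-(TBS-oxy)-1-[3,5-dimethoxy-4-(SEM-oxy)phenyl]propane | CCOC(OCC)c1cc(OC)c(O[C@@H](C)[C@H](O[Si](C)(C)C(C)(C)C)c2cc(OC)c(OCOCC[Si](C)(C)C)c(OC)c2)c(OC)c1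
F4 | step 11 | 4-{[(1R,2S)-1-(TBS-oxy)-1-[3,5-dimethoxy-4-(SEM-oxy)phenyl]propan-2-yl]oxy}-3,5-dimethoxybenzaldehyde | O=Cc1cc(OC)c(O[C@@H](C)[C@H](O[Si](C)(C)C(C)(C)C)c2cc(OC)c(OCOCC[Si](C)(C)C)c(OC)c2)c(OC)c1
F5 | step 9 | ethyl 2-{[(1R,2S)-1-(TBS-oxy)-1-[3,5-dimethoxy-4-(SEM-oxy)phenyl]propan-2-yl]oxy}acetate | CCOC(=O)CO[C@@H](C)[C@H](O[Si](C)(C)C(C)(C)C)c1cc(OC)c(OCOCC[Si](C)(C)C)c(OC)c1
F6 | step 9 | N-methoxy-N-methyl-2-{[(1R,2S)-1-(TBS-oxy)-1-[3,5-dimethoxy-4-(SEM-oxy)phenyl]propan-2-yl]oxy}acetamide | CON(C)C(=O)CO[C@@H](C)[C@H](O[Si](C)(C)C(C)(C)C)c1cc(OC)c(OCOCC[Si](C)(C)C)c(OC)c1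
F7 | step 9 | 3-hydroxy-N-methoxy-N-methyl-2-{[(1R,2S)-1-(TBS-oxy)-1-[3,5-dimethoxy-4-(SEM-oxy)phenyl]propan-2-yl]oxy}butanamide (C2 and C3 undefined) | CON(C)C(=O)C(O[C@@H](C)[C@H](O[Si](C)(C)C(C)(C)C)c1cc(OC)c(OCOCC[Si](C)(C)C)c(OC)c1)C(C)O
F8 | step 9 | 4-hydroxy-3-{[(1R,2S)-1-(TBS-oxy)-1-[3,5-dimethoxy-4-(SEM-oxy)phenyl]propan-2-yl]oxy}pentan-2-one (C3 and C4 undefined) | CC(=O)C(O[C@@H](C)[C@H](O[Si](C)(C)C(C)(C)C)c1cc(OC)c(OCOCC[Si](C)(C)C)c(OC)c1)C(C)O
F9 | step 13 | 4-[(1R,2S)-1-(TBS-oxy)-2-{2,6-dimethoxy-4-[(E)-prop-1-en-1-yl]phenoxy}propyl]-2,6-dimethoxyphenol | C/C=C/c1cc(OC)c(O[C@@H](C)[C@H](O[Si](C)(C)C(C)(C)C)c2cc(OC)c(O)c(OC)c2)c(OC)c1
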